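**Retrosynthetic overview** (indene numbering of the target is used for all ring atoms)

1. 23 ⇐ 22 ⇐ 21: acetylation and ester cleavage come last; the Z-allylic alcohol arm is grown from a C1 vinyl group by hydroboration/B-alkyl Suzuki coupling with the (Z)-iodide 3, and diimide then removes the extra ring alkene.
2. Bicyclic diene 18 ⇐ acyclic dienyne 17: one gold-catalysed formal [4+2] closes the cyclopentane first (C3a–C7a, 5-exo-dig) and the cyclohexadiene second (C6–C7), making C7 and C7a quaternary.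
3. 17 ⇐ 12: an enantioselective boron-enolate Ireland–Claisen rearrangement sets the quaternary C1 and C2; a Sonogashira coupling adds the vinyl group.
4. 12 ⇐ dienol 10 (alkenylcuprate + ethyl but-2-ynoate, then DIBAL-H) + pent-4-ynoic acid.

Assumption: the (S,S)-configured boron controller is taken to give the (2S,3R) acid 14; if the sense of induction is the opposite, the (R,R) reagent is used and nothing else changes.

**Route**

Step 1
Reactants: 1 prop-2-yn-1-ol
Product: 3 (2Z)-3-iodo-2-methylprop-2-en-1-ol, via dimagnesium species 2 (not isolated)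
Conditions: MeMgBr (2.5 equiv), CuI (10 mol %), THF, −10 °C to rt; then I2, −78 to 0 °C; aq. work-up
Reagents that add atoms: methylmagnesium bromide, C[Mg]Br; iodine, II
Why: Hydroxyl-directed copper-catalysed anti-carbomagnesiation of the alkyne puts the methyl on C2 and magnesium on C3 cis to the CH2O group (chelate), and iodinolysis with retention fixes the Z geometry that later becomes the Z-allylic acetate.

Step 2
Reactants: 4 2-bromo-3-methylbut-2-ene; 5 ethyl but-2-ynoate
Product: 9 ethyl (2E)-3,4,5-trimethylhexa-2,4-dienoate, via alkenyllithium 6 (not isolated), via lithium dialkenylcuprate 7 (not isolated), via vinylcopper adduct 8 (not isolated)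
Conditions: 4 (2 equiv), t-BuLi (4 equiv), Et2O, −78 °C; CuI (1 equiv), −40 °C; 5 (1 equiv), THF, −78 °C; MeOH then aq. NH4Cl at −78 °C
Reagents that add atoms: none
Why: Conjugate syn-carbocupration of the 2-ynoate by the Gilman alkenylcuprate places the alkenyl group and copper cis, and protonation at −78 °C with retention gives the 2E dienoate (alkenyl trans to the ester).

Step 3
Reactants: 9 ethyl (2E)-3,4,5-trimethylhexa-2,4-dienoate
Product: 10 (2E)-3,4,5-trimethylhexa-2,4-dien-1-ol
Conditions: DIBAL-H (2.2 equiv), CH2Cl2, −78 °C; Rochelle salt work-up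
Reagents that add atoms: none
Why: 1,2-Reduction of the conjugated ester by DIBAL-H gives the allylic alcohol without touching the alkene geometry.

Step 4
Reactants: 10 (2E)-3,4,5-trimethylhexa-2,4-dien-1-ol; 11 pent-4-ynoic acid
Product: 12 (2E)-3,4,5-trimethylhexa-2,4-dien-1-yl pent-4-ynoate
Conditions: DCC, DMAP (cat.), CH2Cl2, 0 °C to rt
Reagents that add atoms: none
Why: Steglich esterification joins the acid-sensitive dienyl alcohol to the acid under neutral conditions.

Step 5
Reactants: 12 (2E)-3,4,5-trimethylhexa-2,4-dien-1-yl pent-4-ynoate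
Product: 14 (2S,3R)-3-ethenyl-3,4,5-trimethyl-2-(prop-2-yn-1-yl)hex-4-enoic acid, via boron ketene acetal 13 (not isolated)
Conditions: (4S,5S)-2-bromo-1,3-bis{[3,5-bis(trifluoromethyl)phenyl]sulfonyl}-4,5-diphenyl-1,3,2-diazaborolidine (1.3 equiv, from the bis-sulfonamide and BBr3), i-Pr2NEt, CH2Cl2, −78 °C, then −20 °C to rt; aq. work-up
Reagents that add atoms: none
Why: Enantioselective Ireland–Claisen rearrangement of a chiral boron ketene acetal: the Z(O) enolate and the E allyl unit pass through a chair with the alkenyl group and the propargyl chain equatorial, which fixes the relative configuration of the new quaternary carbon (later C1) and the α-carbon (later C2) with the carboxyl cis to the C1 methyl, while the C2-symmetric bis-sulfonamide on boron selects the enolate face and hence the absolute configuration.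

Step 6
Reactants: 14 (2S,3R)-3-ethenyl-3,4,5-trimethyl-2-(prop-2-yn-1-yl)hex-4-enoic acid
Product: 15 methyl (2S,3R)-3-ethenyl-3,4,5-trimethyl-2-(prop-2-yn-1-yl)hex-4-enoate
Conditions: MeI, K2CO3, DMF, rt
Reagents that add atoms: iodomethane, CI
Why: SN2 O-methylation of the carboxylate masks the acid, which would otherwise add to the gold-activated alkyne in step 8, as a methyl ester that is inert there.

Step 7
Reactants: 15 methyl (2S,3R)-3-ethenyl-3,4,5-trimethyl-2-(prop-2-yn-1-yl)hex-4-enoate; 16 bromoethene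
Product: 17 methyl (2S,3R)-3-ethenyl-3,4,5-trimethyl-2-(pent-4-en-2-yn-1-yl)hex-4-enoate
Conditions: PdCl2(PPh3)2 (3 mol %), CuI (6 mol %), Et3N, THF, rt
Reagents that add atoms: none
Why: Sonogashira coupling of the terminal alkyne with vinyl bromide installs the conjugated 1,3-enyne that serves as the four-carbon partner in step 8.

Step 8
Reactants: 17 methyl (2S,3R)-3-ethenyl-3,4,5-trimethyl-2-(pent-4-en-2-yn-1-yl)hex-4-enoate
Product: 18 methyl (1R,2S,7aS)-1-ethenyl-1,7,7,7a-tetramethyl-2,3,7,7a-tetrahydro-1H-indene-2-carboxylate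
Conditions: [(2-biphenylyl)(t-Bu)2P·Au(NCMe)]SbF6 (3 mol %), CH2Cl2, −30 °C to rt
Reagents that add atoms: none
Why: Proposed new method: cationic univalent gold activates the alkyne, the most electron-rich (tetrasubstituted) alkene attacks it 5-exo-dig through C7a to give a cyclopropyl gold carbene, and the tertiary C7 cation is captured by the terminal carbon of the gold-bound diene (C6–C7 bond, formal [4+2]) before proton loss and protodeauration, with the C2 ester staying exo (anti) to the developing C7 bridge so that C7a forms with its methyl cis to the ester and to the C1 methyl; the closest known reaction is the gold-catalysed intramolecular formal [4+2] cycloaddition of 1,6-enynes carrying an alkenyl group on the alkyne with trisubstituted alkenes.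

Step 9
Reactants: 18 methyl (1R,2S,7aS)-1-ethenyl-1,7,7,7a-tetramethyl-2,3,7,7a-tetrahydro-1H-indene-2-carboxylate; 3 (2Z)-3-iodo-2-methylprop-2-en-1-ol
Product: 20 methyl (1R,2S,7aS)-1-[(3Z)-5-hydroxy-4-methylpent-3-en-1-yl]-1,7,7,7a-tetramethyl-2,3,7,7a-tetrahydro-1H-indene-2-carboxylate, via alkylborane 19 (not isolated)
Conditions: 9-BBN-H (1.3 equiv), THF, 0 °C to rt; then 3 (1.2 equiv), Pd(dppf)Cl2 (5 mol %), AsPh3 (10 mol %), Cs2CO3 (3 equiv), DMF/H2O, rt
Reagents that add atoms: none
Why: 9-BBN hydroborates only the monosubstituted vinyl group (anti-Markovnikov), and B-alkyl Suzuki–Miyaura coupling with the vinyl iodide proceeds with retention, so the Z geometry of 3 is carried into the side chain.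

Step 10
Reactants: 20 methyl (1R,2S,7aS)-1-[(3Z)-5-hydroxy-4-methylpent-3-en-1-yl]-1,7,7,7a-tetramethyl-2,3,7,7a-tetrahydro-1H-indene-2-carboxylate
Product: 21 methyl (1R,2S,7aS)-1-[(3Z)-5-hydroxy-4-methylpent-3-en-1-yl]-1,7,7,7a-tetramethyl-2,3,5,6,7,7a-hexahydro-1H-indene-2-carboxylate
Conditions: 2-nitrobenzenesulfonohydrazide, Et3N, CH2Cl2, rt
Reagents that add atoms: none
Why: Diimide reduction (concerted syn transfer of H2) is fastest at the cis-disubstituted C5=C6 bond of the ring diene and leaves the two trisubstituted alkenes untouched, and no stereocentre is formed.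

Step 11
Reactants: 21 methyl (1R,2S,7aS)-1-[(3Z)-5-hydroxy-4-methylpent-3-en-1-yl]-1,7,7,7a-tetramethyl-2,3,5,6,7,7a-hexahydro-1H-indene-2-carboxylate
Product: 22 (1R,2S,7aS)-1-[(3Z)-5-hydroxy-4-methylpent-3-en-1-yl]-1,7,7,7a-tetramethyl-2,3,5,6,7,7a-hexahydro-1H-indene-2-carboxylic acid
Conditions: LiI (5 equiv), pyridine, reflux; dilute HCl work-up
Reagents that add atoms: none
Why: Nucleophilic (SN2) demethylation by iodide attacks the ester methyl group, so it is insensitive to the hindrance at C2 and does not epimerise the α-stereocentre.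

Step 12
Reactants: 22 (1R,2S,7aS)-1-[(3Z)-5-hydroxy-4-methylpent-3-en-1-yl]-1,7,7,7a-tetramethyl-2,3,5,6,7,7a-hexahydro-1H-indene-2-carboxylic acid
Product: 23 (1R,2S,7aS)-1-[(3Z)-5-(acetyloxy)-4-methylpent-3-en-1-yl]-1,7,7,7a-tetramethyl-2,3,5,6,7,7a-hexahydro-1H-indene-2-carboxylic acid
Conditions: Ac2O (1.5 equiv), pyridine, DMAP (cat.), CH2Cl2, 0 °C; aq. NaHCO3, then acidify to pH 3
Reagents that add atoms: acetic anhydride, CC(=O)OC(C)=O
Why: DMAP-catalysed acetylation of the primary allylic alcohol gives the acetate, and the aqueous work-up returns the free, hindered carboxylic acid.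

**Compound list**

1 | prop-2-yn-1-ol | C#CCO | starting material
2 | bromo{(1Z)-3-[(bromomagnesio)oxy]-2-methylprop-1-en-1-yl}magnesium (Mg on carbon cis to CH2O) | Br[Mg]OC/C(C)=C\[Mg]Br | intermediate
3 | (2Z)-3-iodo-2-methylprop-2-en-1-ol | OC/C(C)=C\I | intermediate
4 | 2-bromo-3-methylbut-2-ene | CC(C)=C(C)Br | starting material
5 | ethyl but-2-ynoate | CCOC(=O)C#CC | starting material
6 | (3-methylbut-2-en-2-yl)lithium | [Li]C(C)=C(C)C | intermediate
7 | lithium bis(3-methylbut-2-en-2-yl)cuprate | [Li+].CC(C)=C(C)[Cu-]C(C)=C(C)C | intermediate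
8 | lithium [(1Z)-1-(ethoxycarbonyl)-2,3,4-trimethylpenta-1,3-dien-1-yl](3-methylbut-2-en-2-yl)cuprate | [Li+].CCOC(=O)/C([Cu-]C(C)=C(C)C)=C(\C)C(C)=C(C)C | intermediate
9 | ethyl (2E)-3,4,5-trimethylhexa-2,4-dienoate | CCOC(=O)/C=C(\C)C(C)=C(C)C | intermediate
10 | (2E)-3,4,5-trimethylhexa-2,4-dien-1-ol | OC/C=C(\C)C(C)=C(C)C | intermediate
11 | pent-4-ynoic acid | OC(=O)CCC#C | starting material
12 | (2E)-3,4,5-trimethylhexa-2,4-dien-1-yl pent-4-ynoate | C#CCCC(=O)OC/C=C(\C)C(C)=C(C)C | intermediate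
13 | Z(O) boron ketene acetal of 12 (propargyl chain cis to O–B; boron carries the (4S,5S)-1,3-bis{[3,5-bis(trifluoromethyl)phenyl]sulfonyl}-4,5-diphenyl-1,3,2-diazaborolidine ring) | C#CC/C=C(\OB1N(S(=O)(=O)c2cc(cc(c2)C(F)(F)F)C(F)(F)F)[C@@H](c2ccccc2)[C@H](c2ccccc2)N1S(=O)(=O)c1cc(cc(c1)C(F)(F)F)C(F)(F)F)OC/C=C(\C)C(C)=C(C)C | intermediate
14 | (2S,3R)-3-ethenyl-3,4,5-trimethyl-2-(prop-2-yn-1-yl)hex-4-enoic acid | C=C[C@](C(C)=C(C)C)(C)[C@@H](C(=O)O)CC#C | intermediate
15 | methyl (2S,3R)-3-ethenyl-3,4,5-trimethyl-2-(prop-2-yn-1-yl)hex-4-enoate | C=C[C@](C(C)=C(C)C)(C)[C@@H](C(=O)OC)CC#C | intermediate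
16 | bromoethene (vinyl bromide) | C=CBr | starting material
17 | methyl (2S,3R)-3-ethenyl-3,4,5-trimethyl-2-(pent-4-en-2-yn-1-yl)hex-4-enoate | C=C[C@](C(C)=C(C)C)(C)[C@@H](C(=O)OC)CC#CC=C | intermediate
18 | methyl (1R,2S,7aS)-1-ethenyl-1,7,7,7a-tetramethyl-2,3,7,7a-tetrahydro-1H-indene-2-carboxylate | C=C[C@]1(C)[C@@H](C(=O)OC)CC2=CC=CC(C)(C)[C@@]21C | intermediate
19 | methyl (1R,2S,7aS)-1-[2-(9-borabicyclo[3.3.1]nonan-9-yl)ethyl]-1,7,7,7a-tetramethyl-2,3,7,7a-tetrahydro-1H-indene-2-carboxylate | C1CC2CCCC(C1)B2CC[C@]1(C)[C@@H](C(=O)OC)CC2=CC=CC(C)(C)[C@@]21C | intermediate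
20 | methyl (1R,2S,7aS)-1-[(3Z)-5-hydroxy-4-methylpent-3-en-1-yl]-1,7,7,7a-tetramethyl-2,3,7,7a-tetrahydro-1H-indene-2-carboxylate | OC/C(C)=C\CC[C@]1(C)[C@@H](C(=O)OC)CC2=CC=CC(C)(C)[C@@]21C | intermediate
21 | methyl (1R,2S,7aS)-1-[(3Z)-5-hydroxy-4-methylpent-3-en-1-yl]-1,7,7,7a-tetramethyl-2,3,5,6,7,7a-hexahydro-1H-indene-2-carboxylate | OC/C(C)=C\CC[C@]1(C)[C@@H](C(=O)OC)CC2=CCCC(C)(C)[C@@]21C | intermediate
22 | (1R,2S,7aS)-1-[(3Z)-5-hydroxy-4-methylpent-3-en-1-yl]-1,7,7,7a-tetramethyl-2,3,5,6,7,7a-hexahydro-1H-indene-2-carboxylic acid | OC/C(C)=C\CC[C@]1(C)[C@@H](C(=O)O)CC2=CCCC(C)(C)[C@@]21C | intermediate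
23 | (1R,2S,7aS)-1-[(3Z)-5-(acetyloxy)-4-methylpent-3-en-1-yl]-1,7,7,7a-tetramethyl-2,3,5,6,7,7a-hexahydro-1H-indene-2-carboxylic acid | CC(=O)OC/C(C)=C\CC[C@]1(C)[C@@H](C(=O)O)CC2=CCCC(C)(C)[C@@]21C | target

**Step count and risks**

Total steps: 12. Longest linear sequence: 11 (steps 2 to 12, from 4 and 5); step 1 is a one-step side branch.

The three steps most likely to fail:

Step 8 (gold bicyclisation). The tetrasubstituted alkene may lose out to the C1 vinyl group, the C7 cation may eliminate instead of closing the six-membered ring, or the selectivity at C7a may be poor. The fallback replaces π-acid catalysis by a cation-radical Diels–Alder reaction. It sets out from 17: reduction of the triple bond with Zn(Cu/Ag) couple in MeOH/H2O gives the triene ester methyl (2S,3R)-3-ethenyl-3,4,5-trimethyl-2-[(2Z)-penta-2,4-dien-1-yl]hex-4-enoate F1. Hole catalysis with tris(4-bromophenyl)ammoniumyl hexachloroantimonate, (4-BrC6H4)3N SbCl6, in CH2Cl2 at 0 °C adds the electron-rich tetrasubstituted alkene across the diene to give the 3a,6,7,7a-tetrahydro cycloadduct F2 (alkene at C4=C5, C3a–H). RhCl3·3H2O in EtOH at 70 °C moves that alkene into the trisubstituted C3a=C4 position to give methyl (1R,2S,7aS)-1-ethenyl-1,7,7,7a-tetramethyl-2,3,5,6,7,7a-hexahydro-1H-indene-2-carboxylate F3; the C1 vinyl group has no allylic hydrogen and stays. Hydroboration/Suzuki coupling of F3 with 3 under the conditions of step 9 comes back to the route at 21, and the diimide step is no longer needed.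

Step 5 (enantioselective Ireland–Claisen). The chiral boron enolate must form a quaternary carbon from a dienyl ester, and both the rate and the enantioselectivity are extrapolated from simpler allyl esters. The fallback gives up reagent control for a resolution. It sets out from 12: Bu2BOTf and i-Pr2NEt in CH2Cl2 (−78 °C to rt) give the achiral dibutylboron ketene acetal F4, which rearranges through the same chair and after aqueous work-up gives the racemic acid F5 (14 together with its enantiomer). Crystallisation with 1-phenylethylamine (whichever enantiomer gives the less soluble salt of 14) gives the diastereomerically pure ammonium salt F6, and acidification with dilute HCl comes back to the route at 14.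

Step 9 (hydroboration/Suzuki coupling). The vinyl group sits between two quaternary carbons, and the coupling must compete with protodeboronation and with isomerisation of the iodoallyl alcohol. The fallback builds the Z-alkene by olefination instead of cross-coupling. It sets out from 18: 9-BBN-H, then NaBO3·4H2O, gives the primary alcohol methyl (1R,2S,7aS)-1-(2-hydroxyethyl)-1,7,7,7a-tetramethyl-2,3,7,7a-tetrahydro-1H-indene-2-carboxylate F7. I2, PPh3 and imidazole give the iodide F8. Alkylation of Ph3P=CH2 with F8 gives the homologated phosphonium iodide F9. Its ylide (NaHMDS, THF, −78 °C) is trapped at once with 1-(tert-butyldimethylsilyloxy)propan-2-one, whose α-alkoxy group directs a Z-selective Wittig reaction, to give the silyl ether F10. TBAF in THF removes the silyl group and comes back to the route at 20.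

**Further compounds**

F1 | step 8 | methyl (2S,3R)-3-ethenyl-3,4,5-trimethyl-2-[(2Z)-penta-2,4-dien-1-yl]hex-4-enoate | C=C[C@](C(C)=C(C)C)(C)[C@@H](C(=O)OC)C/C=C\C=C
F2 | step 8 | methyl 1-ethenyl-1,7,7,7a-tetramethyl-2,3,3a,6,7,7a-hexahydro-1H-indene-2-carboxylate (C1, C2, C7a as in 18; C3a either way, erased in the next operation) | C=C[C@]1(C)[C@@H](C(=O)OC)CC2C=CCC(C)(C)[C@@]21C
F3 | step 8 | methyl (1R,2S,7aS)-1-ethenyl-1,7,7,7a-tetramethyl-2,3,5,6,7,7a-hexahydro-1H-indene-2-carboxylate | C=C[C@]1(C)[C@@H](C(=O)OC)CC2=CCCC(C)(C)[C@@]21C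
F4 | step 5 | Z(O) dibutylboron ketene acetal of 12 | C#CC/C=C(\OB(CCCC)CCCC)OC/C=C(\C)C(C)=C(C)C
F5 | step 5 | racemic 3-ethenyl-3,4,5-trimethyl-2-(prop-2-yn-1-yl)hex-4-enoic acid, (2S,3R) and (2R,3S) | C=C[C@](C(C)=C(C)C)(C)[C@@H](C(=O)O)CC#C.C=C[C@@](C(C)=C(C)C)(C)[C@H](C(=O)O)CC#C
F6 | step 5 | 1-phenylethylammonium (2S,3R)-3-ethenyl-3,4,5-trimethyl-2-(prop-2-yn-1-yl)hex-4-enoate (one diastereomer; configuration of the amine not encoded in the SMILES) | C=C[C@](C(C)=C(C)C)(C)[C@@H](C(=O)[O-])CC#C.CC([NH3+])c1ccccc1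
F7 | step 9 | methyl (1R,2S,7aS)-1-(2-hydroxyethyl)-1,7,7,7a-tetramethyl-2,3,7,7a-tetrahydro-1H-indene-2-carboxylate | OCC[C@]1(C)[C@@H](C(=O)OC)CC2=CC=CC(C)(C)[C@@]21C
F8 | step 9 | methyl (1R,2S,7aS)-1-(2-iodoethyl)-1,7,7,7a-tetramethyl-2,3,7,7a-tetrahydro-1H-indene-2-carboxylate | ICC[C@]1(C)[C@@H](C(=O)OC)CC2=CC=CC(C)(C)[C@@]21C
F9 | step 9 | {3-[(1R,2S,7aS)-2-(methoxycarbonyl)-1,7,7,7a-tetramethyl-2,3,7,7a-tetrahydro-1H-inden-1-yl]propyl}triphenylphosphonium iodide | c1ccccc1[P+](c1ccccc1)(c1ccccc1)CCC[C@]1(C)[C@@H](C(=O)OC)CC2=CC=CC(C)(C)[C@@]21C.[I-]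
F10 | step 9 | methyl (1R,2S,7aS)-1-[(3Z)-5-(tert-butyldimethylsilyloxy)-4-methylpent-3-en-1-yl]-1,7,7,7a-tetramethyl-2,3,7,7a-tetrahydro-1H-indene-2-carboxylate | CC(C)(C)[Si](C)(C)OC/C(C)=C\CC[C@]1(C)[C@@H](C(=O)OC)CC2=CC=CC(C)(C)[C@@]21C
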